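Ring A (C4a, C5, C6, C7, quaternary C8, C8a) is a 6,6-dialkylcyclohexa-2,4-dienone oxygenated at C5, C7 and C8a, so it is cut into a four-carbon cyclobutenone (C7, C4a, C8a, C8) and a two-carbon siloxyalkyne (C6, C5). Heating the two triggers a 4π opening, ketene–alkyne [2+2], second 4π opening and 6π closure that form C6–C7 and C4a–C5, re-form C7–C8 and leave all six substituents, O1 included, in place; because C8 bears no hydrogen the dienone cannot aromatise. The precursor is a 3-alkoxy-4-lavandulyl-4-prenylcyclobut-2-enone whose alkoxy group is the O1–C2–C3 ester chain; ring B is closed afterwards by C4a acylation.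

Key step: step 15

Remark (stereochemistry, assumption): the lavandulyl CH of the target is R only because its CH2 carries C8; spatially it is that of (S)-lavandulol, C=C(C)[C@H](CC=C(C)C)CO, and the (R)-alcohol would give the epimer. (S)-Lavandulol is assumed purchasable as the single enantiomer (otherwise by lipase resolution of the racemate).

Remark (design): an ethynyl ether of a β-hydroxy ester would not survive the strong bases that ynol ether synthesis needs (retro-aldol, β-elimination). The O1 chain is therefore attached to the preformed four-membered ring by Mitsunobu inversion. The tert-butyl esters are later cleaved with TMSOTf/2,6-lutidine instead of a protic acid, which the three alkenes and the silyl dienol ether would not tolerate.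

Names: prenyl = 3-methylbut-2-en-1-yl; (2R)-lavandulyl = (2R)-5-methyl-2-(prop-1-en-2-yl)hex-4-en-1-yl. From compound 28 on, ring atoms carry chromanone numbers (O1, C2, C3, C4, C4a, C5–C8, C8a).

**Cyclobutenone fragment**

Step 1
Reactants: 1 (S)-lavandulol
Product: 2 (S)-lavandulyl iodide, (3S)-3-(iodomethyl)-2,6-dimethylhepta-1,5-diene
Conditions: I2, PPh3, imidazole, CH2Cl2, 0 °C to rt
Reagents that add atoms: iodine, [I][I]
Why: Appel iodination replaces the primary hydroxyl by SN2 at the CH2 group, so the neighbouring stereocentre is not involved.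

Step 2
Reactants: 2 (S)-lavandulyl iodide; 3 diethyl malonate
Product: 4 diethyl 2-[(2R)-lavandulyl]propanedioate
Conditions: NaH, 3 (3 equiv), THF/DMF, 0 to 60 °C
Reagents that add atoms: none
Why: Malonic ester alkylation, in which the soft, weakly basic malonate anion should prefer SN2 to E2 on the β-branched primary iodide and the excess of 3 suppresses double alkylation; the descriptor changes from S to R only through the new CIP priorities.

Step 3
Reactants: 4 diethyl 2-[(2R)-lavandulyl]propanedioate; 5 prenyl bromide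
Product: 6 diethyl 2-prenyl-2-[(2R)-lavandulyl]propanedioate
Conditions: NaH, THF, 0 °C to rt
Reagents that add atoms: none
Why: Second malonic ester alkylation with a reactive allylic bromide builds the quaternary carbon that becomes C8; it is not a stereocentre here because the two esters are identical.

Step 4
Reactants: 6 diethyl 2-prenyl-2-[(2R)-lavandulyl]propanedioate
Product: 8 5-methyl-2-[(2R)-lavandulyl]hex-4-enoic acid (both C2 epimers), via dialkylmalonic acid 7 (not isolated)
Conditions: KOH, EtOH/H2O, reflux; HCl to pH 2, 0 °C; pyridine, 115 °C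
Reagents that add atoms: potassium hydroxide, [K+].[OH-]
Why: Saponification and decarboxylation of the malonic acid (malonic ester synthesis) under non-acidic heating that spares the alkenes; the C2 epimer mixture is harmless because C2 becomes the sp2 ketene carbon in step 5.

Step 5
Reactants: 8 5-methyl-2-[(2R)-lavandulyl]hex-4-enoic acid; 9 ethoxyacetylene
Product: 12 3-ethoxy-4-prenyl-4-[(2R)-lavandulyl]cyclobut-2-en-1-one (both C4 epimers), via acid chloride 10 (not isolated), via dialkylketene 11 (not isolated)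
Conditions: (COCl)2, cat. DMF, CH2Cl2, 0 °C, evaporate; 9 (4 equiv), Et3N, MeCN, rt to 40 °C
Reagents that add atoms: none
Why: Dehydrochlorination gives the dialkylketene, which undergoes ketene–ynol ether [2+2] cycloaddition with its carbonyl carbon bonding to the nucleophilic CH terminus of 9; the excess of the electron-rich alkyne and the low temperature should outrun addition of the ketene to its own alkenes.

Step 6
Reactants: 12 3-ethoxy-4-prenyl-4-[(2R)-lavandulyl]cyclobut-2-en-1-one
Product: 13 3-hydroxy-4-prenyl-4-[(2R)-lavandulyl]cyclobut-2-en-1-one (enol of the 2,2-dialkylcyclobutane-1,3-dione)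
Conditions: 1 M HCl, THF, rt
Reagents that add atoms: water, O
Why: Hydrolysis of a vinylogous ester in cold dilute acid, which the alkenes tolerate, gives the strongly acidic vinylogous acid; the ring carbon bearing the two chains ceases to be a stereocentre because the two carbonyl carbons exchange by tautomerism.

Step 7
Reactants: 14 tert-butyl (3S)-3-hydroxybutanoate
Product: 15 tert-butyl (2S,3S)-3-hydroxy-2-methylbutanoate
Conditions: LiN(i-Pr)2 (2.2 equiv), THF, −78 to −20 °C; MeI, DMPU, −78 to 0 °C
Reagents that add atoms: iodomethane, IC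
Why: Fráter–Seebach alkylation, in which the chelated lithium alkoxide–enolate is methylated on the face away from the C4 methyl group, setting C2 anti to the hydroxyl group (2S,3S).

Step 8
Reactants: 13 3-hydroxy-4-prenyl-4-[(2R)-lavandulyl]cyclobut-2-en-1-one; 15 tert-butyl (2S,3S)-3-hydroxy-2-methylbutanoate
Product: 16 tert-butyl (2S,3R)-2-methyl-3-({3-oxo-4-prenyl-4-[(2R)-lavandulyl]cyclobut-1-en-1-yl}oxy)butanoate (both ring C4 epimers)
Conditions: PPh3, DIAD, THF, 0 °C to rt
Reagents that add atoms: none
Why: Mitsunobu O-alkylation of a vinylogous acid, in which the symmetric enolate of 13 displaces the oxyphosphonium group with inversion (3S to 3R) to give the syn (2S,3R) chain of the cis-2,3-dimethylchromanone; either oxygen leads to the same enol ether.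

**Siloxyalkyne fragment**

Step 9
Reactants: 17 (4S)-4-benzyl-1,3-oxazolidin-2-one; 18 pentanoyl chloride
Product: 19 (4S)-4-benzyl-3-pentanoyl-1,3-oxazolidin-2-one
Conditions: n-BuLi, THF, −78 °C; then 18, −78 to 0 °C
Reagents that add atoms: none
Why: N-Acylation of the lithiated oxazolidinone by the acid chloride, which does not touch the auxiliary stereocentre.

Step 10
Reactants: 19 (4S)-4-benzyl-3-pentanoyl-1,3-oxazolidin-2-one; 20 tert-butyl bromoacetate
Product: 21 tert-butyl (3R)-3-{[(4S)-4-benzyl-2-oxo-1,3-oxazolidin-3-yl]carbonyl}hexanoate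
Conditions: NaN(SiMe3)2, THF, −78 °C; 20, −78 to −40 °C
Reagents that add atoms: none
Why: Evans alkylation, in which the chelated sodium Z-enolate is alkylated on the face opposite the benzyl group, setting the (R) centre that becomes the arm stereocentre.

Step 11
Reactants: 21 tert-butyl (3R)-3-{[(4S)-4-benzyl-2-oxo-1,3-oxazolidin-3-yl]carbonyl}hexanoate
Product: 22 tert-butyl (3R)-3-(hydroxymethyl)hexanoate
Conditions: LiBH4, H2O (1 equiv), Et2O, 0 °C
Reagents that add atoms: none
Why: Borohydride reduction of the activated imide carbonyl releases the auxiliary and leaves the hindered tert-butyl ester and the stereocentre intact.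

Step 12
Reactants: 22 tert-butyl (3R)-3-(hydroxymethyl)hexanoate
Product: 23 tert-butyl (3R)-3-formylhexanoate
Conditions: TEMPO (cat.), PhI(OAc)2, CH2Cl2, rt
Reagents that add atoms: none
Why: Oxoammonium (TEMPO) oxidation of a primary alcohol stops at the aldehyde in the absence of water and is mild enough not to enolise the α-stereocentre.

Step 13
Reactants: 23 tert-butyl (3R)-3-formylhexanoate
Product: 24 tert-butyl (3R)-3-ethynylhexanoate
Conditions: dimethyl (1-diazo-2-oxopropyl)phosphonate, K2CO3, MeOH, 0 °C to rt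
Reagents that add atoms: dimethyl (1-diazo-2-oxopropyl)phosphonate, CC(=O)C(=[N+]=[N-])P(=O)(OC)OC
Why: Ohira–Bestmann homologation (olefination to the diazoalkene, loss of nitrogen, 1,2-hydrogen shift); cold carbonate in methanol should leave the tert-butyl ester and the α-stereocentre unchanged.

Step 14
Reactants: 24 tert-butyl (3R)-3-ethynylhexanoate
Product: 27 tert-butyl (3R)-3-{[tri(propan-2-yl)silyl]oxyethynyl}hexanoate, via lithium acetylide 25 (not isolated), via lithium ynolate 26 (not isolated)
Conditions: n-BuLi (1.0 equiv), THF, −78 °C; LiOOt-Bu (from t-BuOOH and LiN(SiMe3)2), −78 to 0 °C; TIPSOTf, −78 to 0 °C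
Reagents that add atoms: lithium tert-butyl peroxide, CC(C)(C)OO[Li]; triisopropylsilyl trifluoromethanesulfonate, CC(C)[Si](C(C)C)(C(C)C)OS(=O)(=O)C(F)(F)F
Why: Oxidation of the lithium acetylide by the electrophilic peroxide oxygen gives the ynolate, which the bulky silyl triflate traps on oxygen; deprotonation of the sp C–H at −78 °C is much faster than attack on or enolisation of the tert-butyl ester.

**Union and endgame**

Step 15
Reactants: 16 tert-butyl (2S,3R)-2-methyl-3-({3-oxo-4-prenyl-4-[(2R)-lavandulyl]cyclobut-1-en-1-yl}oxy)butanoate; 27 tert-butyl (3R)-3-{[tri(propan-2-yl)silyl]oxyethynyl}hexanoate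
Product: 31 (8R)-ring A dienone (C8 prenyl and (2R)-lavandulyl, C7=O, C6–[(R)-CH(n-Pr)CH2CO2t-Bu], C5–OSi(i-Pr)3, C4a–H, C8a–O–[(2S,3R)-CH(CH3)CH(CH3)CO2t-Bu]), via vinylketene 28 (not isolated), via 4-alkenylcyclobutenone 29 (not isolated), via dienylketene 30 (not isolated)
Conditions: 27 (2 equiv), toluene, 80 °C (to 100 °C only if 29 persists), sealed tube; Et3N-deactivated silica, then preparative HPLC to separate the C8 epimers
Reagents that add atoms: none
Why: Thermal 4π opening of 16 (C7–C8 bond) gives vinylketene 28, whose ketene carbon C7 is attacked by the nucleophilic β-carbon of the siloxyalkyne (future C6), so that the [2+2] cycloaddition forms C6–C7 and C4a–C5 in 29; a second 4π opening gives dienylketene 30, and 6π disrotatory electrocyclisation between C7 and the fully substituted C8 closes ring A. The closest known reaction is the Danheiser benzannulation of cyclobutenones with alkoxy- and siloxyalkynes, together with the related resorcinol synthesis from 3-siloxycyclobutenones; here the usual last tautomerisation to a phenol is impossible because C8 carries no hydrogen, so the 6,6-dialkylcyclohexa-2,4-dienone is the end point. Ring A is closed in a pericyclic, not an ionic, mode, which is why the hindered quaternary terminus should be tolerated. C8 is the only new stereocentre: the C4 configuration of 16 is erased in 28, and C8 is set by the torquoselectivity of the closure, biased only by the lavandulyl CH and the remote O1 chain, so both epimers are expected and the (8R) isomer is separated. The step needs regioselectivity in the [2+2], which the polarity of ketene and ynol ether secures (it also puts O1 on C8a and the silyloxy group on C5), and a temperature low enough to avoid a [3,3] shift of the C8 prenyl group to C4a and capture of the ketenes by the pendant alkenes, for which the excess of the very electron-rich alkyne and 80 °C are chosen.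

Step 16
Reactants: 31 (8R)-ring A dienone bis(tert-butyl ester)
Product: 33 (8R)-ring A dienone diacid (C5–OSi(i-Pr)3 retained), via bis(trimethylsilyl) ester 32 (not isolated)
Conditions: TMSOTf, 2,6-lutidine, CH2Cl2, 0 °C to rt; pH 5 buffer work-up
Reagents that add atoms: none
Why: Silyl triflate-mediated tert-butyl ester cleavage (carbonyl O-silylation, loss of isobutene to the buffered base) needs no protic acid, so the alkenes, the enol ether and the silyl dienol ether should survive; the labile trimethylsilyl esters hydrolyse on work-up.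

Step 17
Reactants: 33 (8R)-ring A dienone diacid
Product: 36 (2R,3S,8R)-5-[tri(propan-2-yl)silyl]oxy chromanone acid (rings A and B closed, arm acid free), via bis(trifluoroacetic) mixed anhydride 34 (not isolated), via ring-closed arm mixed anhydride 35 (not isolated)
Conditions: (CF3CO)2O (2.5 equiv), CH2Cl2, −20 to 0 °C; aq. NaHCO3/THF work-up
Reagents that add atoms: water, O
Why: Mixed-anhydride Friedel–Crafts-type acylation, in which the O1-tethered acyl group attacks the enol ether carbon C4a through a six-membered transition state and proton loss restores the dienone to close ring B; the arm anhydride has no carbon nucleophile within reach and is hydrolysed on work-up, and the cold acidic medium leaves C2 and C3 untouched.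

Step 18
Reactants: 36 (2R,3S,8R)-5-[tri(propan-2-yl)silyl]oxy chromanone acid
Product: 37 CNP0266113.2, (3R)-3-{(2R,3S,8R)-5-hydroxy-2,3-dimethyl-4,7-dioxo-8-prenyl-8-[(2R)-lavandulyl]-3,4,7,8-tetrahydro-2H-chromen-6-yl}hexanoic acid
Conditions: HF·pyridine, pyridine, THF, 0 °C
Reagents that add atoms: none
Why: Fluoride cleavage of the silyl enol ether under mildly acidic, buffered conditions frees the C5 enol, which is hydrogen-bonded to the C4 carbonyl; no base is present that could epimerise C3 or open ring B by β-elimination of O1.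

**Compound list**

1 | (S)-lavandulol, (2S)-5-methyl-2-(prop-1-en-2-yl)hex-4-en-1-ol | C=C(C)[C@H](CC=C(C)C)CO | starting material
2 | (S)-lavandulyl iodide, (3S)-3-(iodomethyl)-2,6-dimethylhepta-1,5-diene | IC[C@@H](CC=C(C)C)C(C)=C | intermediate
3 | diethyl malonate | CCOC(=O)CC(=O)OCC | starting material
4 | diethyl 2-[(2R)-lavandulyl]propanedioate | C=C(C)[C@H](CC=C(C)C)CC(C(=O)OCC)C(=O)OCC | intermediate
5 | prenyl bromide, 1-bromo-3-methylbut-2-ene | CC(C)=CCBr | starting material
6 | diethyl 2-prenyl-2-[(2R)-lavandulyl]propanedioate | C=C(C)[C@H](CC=C(C)C)CC(CC=C(C)C)(C(=O)OCC)C(=O)OCC | intermediate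
7 | 2-prenyl-2-[(2R)-lavandulyl]propanedioic acid | C=C(C)[C@H](CC=C(C)C)CC(CC=C(C)C)(C(=O)O)C(=O)O | intermediate (not isolated)
8 | 5-methyl-2-[(2R)-lavandulyl]hex-4-enoic acid (both C2 epimers) | C=C(C)[C@H](CC=C(C)C)CC(CC=C(C)C)C(=O)O | intermediate
9 | ethoxyacetylene (ethoxyethyne) | CCOC#C | starting material
10 | 5-methyl-2-[(2R)-lavandulyl]hex-4-enoyl chloride | C=C(C)[C@H](CC=C(C)C)CC(CC=C(C)C)C(=O)Cl | intermediate (not isolated)
11 | dialkylketene, 5-methyl-2-[(2R)-lavandulyl]hexa-1,4-dien-1-one | C=C(C)[C@H](CC=C(C)C)CC(CC=C(C)C)=C=O | intermediate (not isolated)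
12 | 3-ethoxy-4-prenyl-4-[(2R)-lavandulyl]cyclobut-2-en-1-one (both C4 epimers) | CCOC1=CC(=O)C1(CC=C(C)C)C[C@@H](CC=C(C)C)C(C)=C | intermediate
13 | 3-hydroxy-4-prenyl-4-[(2R)-lavandulyl]cyclobut-2-en-1-one (dione enol) | OC1=CC(=O)C1(CC=C(C)C)C[C@@H](CC=C(C)C)C(C)=C | intermediate
14 | tert-butyl (3S)-3-hydroxybutanoate | C[C@H](O)CC(=O)OC(C)(C)C | starting material
15 | tert-butyl (2S,3S)-3-hydroxy-2-methylbutanoate | C[C@H](O)[C@H](C)C(=O)OC(C)(C)C | intermediate
16 | tert-butyl (2S,3R)-2-methyl-3-({3-oxo-4-prenyl-4-[(2R)-lavandulyl]cyclobut-1-en-1-yl}oxy)butanoate (both ring C4 epimers) | O=C1C=C(O[C@H](C)[C@H](C)C(=O)OC(C)(C)C)C1(CC=C(C)C)C[C@@H](CC=C(C)C)C(C)=C | intermediate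
17 | (4S)-4-benzyl-1,3-oxazolidin-2-one | O=C1N[C@@H](Cc2ccccc2)CO1 | starting material
18 | pentanoyl chloride | CCCCC(Cl)=O | starting material
19 | (4S)-4-benzyl-3-pentanoyl-1,3-oxazolidin-2-one | CCCCC(=O)N1[C@@H](Cc2ccccc2)COC1=O | intermediate
20 | tert-butyl bromoacetate | BrCC(=O)OC(C)(C)C | starting material
21 | tert-butyl (3R)-3-{[(4S)-4-benzyl-2-oxo-1,3-oxazolidin-3-yl]carbonyl}hexanoate | O=C(N1[C@@H](Cc2ccccc2)COC1=O)[C@H](CCC)CC(=O)OC(C)(C)C | intermediate
22 | tert-butyl (3R)-3-(hydroxymethyl)hexanoate | OC[C@H](CCC)CC(=O)OC(C)(C)C | intermediate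
23 | tert-butyl (3R)-3-formylhexanoate | O=C[C@H](CCC)CC(=O)OC(C)(C)C | intermediate
24 | tert-butyl (3R)-3-ethynylhexanoate | C#C[C@H](CCC)CC(=O)OC(C)(C)C | intermediate
25 | lithium acetylide of 24 | [Li]C#C[C@H](CCC)CC(=O)OC(C)(C)C | intermediate (not isolated)
26 | lithium ynolate, lithium (3R)-3-(2-tert-butoxy-2-oxoethyl)hex-1-yn-1-olate | [Li]OC#C[C@H](CCC)CC(=O)OC(C)(C)C | intermediate (not isolated)
27 | tert-butyl (3R)-3-{[tri(propan-2-yl)silyl]oxyethynyl}hexanoate | CC(C)[Si](C(C)C)(C(C)C)OC#C[C@H](CCC)CC(=O)OC(C)(C)C | intermediate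
28 | vinylketene from 16 (O=C7=C4aH–C8a(O-chain)=C8(prenyl)(lavandulyl)) | O=C=CC(O[C@H](C)[C@H](C)C(=O)OC(C)(C)C)=C(CC=C(C)C)C[C@@H](CC=C(C)C)C(C)=C | intermediate (not isolated)
29 | 2-(arm)-3-silyloxy-4-alkenylcyclobut-2-en-1-one ([2+2] adduct of 28 and 27) | O=C1C([C@H](CCC)CC(=O)OC(C)(C)C)=C(O[Si](C(C)C)(C(C)C)C(C)C)C1C(O[C@H](C)[C@H](C)C(=O)OC(C)(C)C)=C(CC=C(C)C)C[C@@H](CC=C(C)C)C(C)=C | intermediate (not isolated)
30 | dienylketene (O=C7=C6(arm)–C5(OSi)=C4aH–C8a(O-chain)=C8(prenyl)(lavandulyl)) | O=C=C([C@H](CCC)CC(=O)OC(C)(C)C)C(O[Si](C(C)C)(C(C)C)C(C)C)=CC(O[C@H](C)[C@H](C)C(=O)OC(C)(C)C)=C(CC=C(C)C)C[C@@H](CC=C(C)C)C(C)=C | intermediate (not isolated)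
31 | (8R)-ring A dienone, bis(tert-butyl ester), C5–OSi(i-Pr)3, C4a–H, O1 chain (2S,3R) on C8a | C=C(C)[C@H](CC=C(C)C)C[C@@]1(CC=C(C)C)C(=O)C([C@H](CCC)CC(=O)OC(C)(C)C)=C(O[Si](C(C)C)(C(C)C)C(C)C)C=C1O[C@H](C)[C@H](C)C(=O)OC(C)(C)C | intermediate
32 | bis(trimethylsilyl) ester of 33 | C=C(C)[C@H](CC=C(C)C)C[C@@]1(CC=C(C)C)C(=O)C([C@H](CCC)CC(=O)O[Si](C)(C)C)=C(O[Si](C(C)C)(C(C)C)C(C)C)C=C1O[C@H](C)[C@H](C)C(=O)O[Si](C)(C)C | intermediate (not isolated)
33 | (8R)-ring A dienone diacid, C5–OSi(i-Pr)3 | C=C(C)[C@H](CC=C(C)C)C[C@@]1(CC=C(C)C)C(=O)C([C@H](CCC)CC(=O)O)=C(O[Si](C(C)C)(C(C)C)C(C)C)C=C1O[C@H](C)[C@H](C)C(=O)O | intermediate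
34 | bis(trifluoroacetic) mixed anhydride of 33 | C=C(C)[C@H](CC=C(C)C)C[C@@]1(CC=C(C)C)C(=O)C([C@H](CCC)CC(=O)OC(=O)C(F)(F)F)=C(O[Si](C(C)C)(C(C)C)C(C)C)C=C1O[C@H](C)[C@H](C)C(=O)OC(=O)C(F)(F)F | intermediate (not isolated)
35 | ring-B-closed chromanone, arm as trifluoroacetic mixed anhydride | C=C(C)[C@H](CC=C(C)C)C[C@@]1(CC=C(C)C)C(=O)C([C@H](CCC)CC(=O)OC(=O)C(F)(F)F)=C(O[Si](C(C)C)(C(C)C)C(C)C)C2=C1O[C@H](C)[C@H](C)C2=O | intermediate (not isolated)
36 | (2R,3S,8R)-5-[tri(propan-2-yl)silyl]oxy chromanone acid | C=C(C)[C@H](CC=C(C)C)C[C@@]1(CC=C(C)C)C(=O)C([C@H](CCC)CC(=O)O)=C(O[Si](C(C)C)(C(C)C)C(C)C)C2=C1O[C@H](C)[C@H](C)C2=O | intermediate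
37 | CNP0266113.2, (3R)-3-{(2R,3S,8R)-5-hydroxy-2,3-dimethyl-4,7-dioxo-8-prenyl-8-[(2R)-lavandulyl]-3,4,7,8-tetrahydro-2H-chromen-6-yl}hexanoic acid | C=C(C)[C@H](CC=C(C)C)C[C@@]1(CC=C(C)C)C(=O)C([C@H](CCC)CC(=O)O)=C(O)C2=C1O[C@H](C)[C@H](C)C2=O | target

**Step count and risk**

Total steps: 18. Longest linear sequence: 11 steps from 1 (steps 1–6, 8, 15–18); the siloxyalkyne branch has 6 steps before the union.

Steps most likely to fail:

Step 15. What may go wrong: the first ring opening of the vinylogous ester 16 may need a temperature at which the siloxyalkyne is consumed, the β-alkoxy ester chain eliminates, the ketenes are captured by the pendant alkenes or the C8 prenyl group migrates by [3,3] shift. The closure may also show no facial preference at C8. Fallback: the annulation is moved to the chain-free substrate type for which the reaction with siloxyalkynes is documented, and the O1 chain is attached afterwards. Setting out from 13, silylation (Et3SiCl, Et3N, CH2Cl2) should give 3-(triethylsilyloxy)-4-prenyl-4-[(2R)-lavandulyl]cyclobut-2-en-1-one F1. F1 can be heated harder with 27 because it carries no eliminable chain, and should give the (8R)-bis-silyl ring A dienone F2 (C8a–OSiEt3, C5–OSi(i-Pr)3; C8 epimers separated here). AcOH/THF/H2O should remove only the triethylsilyl group to give the (8R)-C8a enol F3. Mitsunobu reaction of F3 with 15 (PPh3, DIAD) should then alkylate the less hindered C8a oxygen with inversion, coming back to the route at 31.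

Step 17. What may go wrong: C4a of the push–pull dienol ether may be too weak a nucleophile for the mixed anhydride. Intermolecular trifluoroacetylation of C4a, acid-induced loss of the silyl group followed by lactonisation of the arm onto O5, or addition of trifluoroacetic acid to the alkenes could then overtake ring closure. Fallback: acid-free activation and Lewis-acid-promoted acylation. Setting out from 33, 1-chloro-N,N,2-trimethylprop-1-en-1-amine (CH2Cl2, 0 °C) should give the bis(acid chloride) F4 under neutral conditions. ZnCl2 (or Me2AlCl) at −40 °C should then promote Friedel–Crafts-type acylation of C4a to the ring-B-closed arm acid chloride F5, which aqueous NaHCO3 work-up hydrolyses, coming back to the route at 36.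

Step 8. What may go wrong: the oxyphosphonium intermediate of the α-branched β-hydroxy ester may lose a proton faster than it is displaced (E2 to tert-butyl angelate), and the hindered enolate oxygens may react slowly. Fallback: the O–C bond is made at the ring carbon with retention instead of by SN2 at the chain carbon. Setting out from 13, oxalyl chloride/cat. DMF should give the vinylogous acid chloride 3-chloro-4-prenyl-4-[(2R)-lavandulyl]cyclobut-2-en-1-one F6. The syn alcohol comes from an Evans aldol reaction of purchased (4S)-4-benzyl-3-propanoyl-1,3-oxazolidin-2-one with acetaldehyde (Bu2BOTf, i-Pr2NEt), giving (4S)-4-benzyl-3-[(2S,3R)-3-hydroxy-2-methylbutanoyl]-1,3-oxazolidin-2-one F7. LiOH/H2O2 cleavage gives (2S,3R)-3-hydroxy-2-methylbutanoic acid F8, and O-tert-butyl-N,N'-diisopropylisourea gives tert-butyl (2S,3R)-3-hydroxy-2-methylbutanoate F9. The lithium alkoxide of F9 (LiN(SiMe3)2, THF, −78 °C) adds to F6 and chloride is expelled (addition–elimination), coming back to the route at 16.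

**Further compounds**

F1 | step 15 | 3-(triethylsilyloxy)-4-prenyl-4-[(2R)-lavandulyl]cyclobut-2-en-1-one | CC[Si](CC)(CC)OC1=CC(=O)C1(CC=C(C)C)C[C@@H](CC=C(C)C)C(C)=C
F2 | step 15 | (8R)-bis-silyl ring A dienone (C8a–OSiEt3, C5–OSi(i-Pr)3, arm tert-butyl ester) | C=C(C)[C@H](CC=C(C)C)C[C@@]1(CC=C(C)C)C(=O)C([C@H](CCC)CC(=O)OC(C)(C)C)=C(O[Si](C(C)C)(C(C)C)C(C)C)C=C1O[Si](CC)(CC)CC
F3 | step 15 | (8R)-C8a enol (C5–OSi(i-Pr)3, arm tert-butyl ester) | C=C(C)[C@H](CC=C(C)C)C[C@@]1(CC=C(C)C)C(=O)C([C@H](CCC)CC(=O)OC(C)(C)C)=C(O[Si](C(C)C)(C(C)C)C(C)C)C=C1O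
F4 | step 17 | bis(acid chloride) of 33 | C=C(C)[C@H](CC=C(C)C)C[C@@]1(CC=C(C)C)C(=O)C([C@H](CCC)CC(=O)Cl)=C(O[Si](C(C)C)(C(C)C)C(C)C)C=C1O[C@H](C)[C@H](C)C(=O)Cl
F5 | step 17 | ring-B-closed arm acid chloride | C=C(C)[C@H](CC=C(C)C)C[C@@]1(CC=C(C)C)C(=O)C([C@H](CCC)CC(=O)Cl)=C(O[Si](C(C)C)(C(C)C)C(C)C)C2=C1O[C@H](C)[C@H](C)C2=O
F6 | step 8 | 3-chloro-4-prenyl-4-[(2R)-lavandulyl]cyclobut-2-en-1-one | ClC1=CC(=O)C1(CC=C(C)C)C[C@@H](CC=C(C)C)C(C)=C
F7 | step 8 | (4S)-4-benzyl-3-[(2S,3R)-3-hydroxy-2-methylbutanoyl]-1,3-oxazolidin-2-one | C[C@@H](O)[C@H](C)C(=O)N1[C@@H](Cc2ccccc2)COC1=O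
F8 | step 8 | (2S,3R)-3-hydroxy-2-methylbutanoic acid | C[C@@H](O)[C@H](C)C(=O)O
F9 | step 8 | tert-butyl (2S,3R)-3-hydroxy-2-methylbutanoate | C[C@@H](O)[C@H](C)C(=O)OC(C)(C)C
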